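## Analysis of the target

Atom numbers follow lindenane numbering (C1–C15, primed in the second half); β is the face of the C14 methyl group.

- Compound 29 (CNP0265879.1) is a C2-symmetric dimer of two identical lindenane trienolide halves. They are joined by a cyclobutane made of C8, C9, C9′ and C8′ (new bonds C8–C8′ and C9–C9′), so 29 is the head-to-head [2+2] dimer across the enol-lactone double bond C8=C9 of monomer 28.
- Each half has a 3/5/6/5 skeleton: cyclopropane C1–C2–C3 fused to cyclopentane ring A (C1, C3, C4, C5, C10, with exocyclic C4=C15), cyclohexane ring B (C5–C10) and butenolide ring C (C7, C8, O, C12, C11, methyl C13 on C11).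
- Of the twelve stereocentres, C1, C3, C5 and C10 of each half belong to the monomer. The cyclopropane CH2 (C2) is β like C14, and H-5 is α, so rings A and B are trans-fused and the C6 branch is cis to C14.
- C8 and C9 arise in the dimerisation. Both new bonds lie on the α face of each half, and the halves are anti across the four-membered ring.
- Sensitive groups are the vinylcyclopropane C15=C4–C3 (acid, electrophilic halogen, late transition metals) and the cross-conjugated enol lactone (base, nucleophiles, light).
- The difficulty lies in the monomer: quaternary C10 sits between C1 and C5, the cyclopropane is on the more crowded β face, and one enantiomer is needed because two molecules are paired at the end.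
- The strategy rests on ring C. The lactone oxygen sits on C8, C8 is bonded to C7, and C7=C11 is exocyclic to ring B. Read backwards, this is an enolised C8 ketone next to a dehydrated aldol at C11. The resulting 1,3-pattern C8(=O)/C11(–OH) is what an isoxazoline C8=N–O–C11 releases on N–O cleavage, so ring B can be closed by bonding C8 to C7.

## Retrosynthetic reasoning

**29 to 28.** The cyclobutane bonds C8–C8′ and C9–C9′ are cut by a retro-[2+2]. Both halves are identical and related by the C2 axis, so the problem reduces to one enantiomer of 28. The forward photodimerisation must be head-to-head, use the α face of both partners and give the anti arrangement.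

**28 to 24.** Opening the C12–O lactone bond and rehydrating C7=C11 leads to β-hydroxy ketone 26 (C8 ketone, C11 tertiary alcohol carrying the ester). Compound 26 is the N–O cleavage product of isoxazoline 24. All oxygen atoms of ring C are then in place at the right oxidation level.

**24 to 22 (key disconnection).** Bonds C7–C8 and O–C11 are cut by a retro-(3+2) cycloaddition, which opens ring B and gives ring A aldoxime 22 with its (E)-enoate arm. Ring B has no lasting stereocentre of its own, so this cut leaves every stereocentre of the monomer in ring A. The forward reaction has to solve regiochemistry only, because C7 and C11 become sp2 later.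

**22 to 17.** The oxime comes from the C8 aldehyde, masked as the diethyl acetal in 20. C4=C15 comes from ketone 19, and 19 from alcohol 18. The cyclopropane (C2) is removed from 18 to give allylic alcohol 17. In 17 the C4 hydroxyl is cis to the C6 arm and therefore on the β face, so a hydroxyl-directed methylene transfer places C2 where the target has it.

**17 to 11.** C7=C11 is cut by a Wittig disconnection to lactol 15 and ylide 16, which also frees the C4 hydroxyl. Lactol 15 comes from allylic lactone 14, 14 from iodolactone 13 by elimination, and 13 from ester 11 through acid 12. The iodolactonisation puts oxygen on C4 cis to C6 by ring constraint, and the elimination moves the double bond from C3=C4 to C1=C3.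

**11 to 8.** The C5–C6 bond is cut by a Claisen disconnection to allylic alcohol 9 and orthoester 3. The shift is suprafacial, so the C3 carbinol of 9 (hydroxyl cis to the methyl group) dictates C5. Alcohol 9 comes from enone 8 by a catalyst-controlled reduction.

**8 to 1.** The allylic CH2 of 7 is the only allylic position with hydrogen, so 8 comes from 7 by allylic oxidation. Acetal 7 comes from ester 5 through aldehyde 6. The C10–C9 bond of 5 is cut by a second Claisen disconnection to alcohol 2 and orthoester 3, and 2 comes from enone 1 by enantioselective reduction.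

A conjugate addition with enolate alkylation on 1 would be shorter. It would leave C5 and the cyclopropane face to the small steric difference between a methyl and a CH2R group on C10. The two sigmatropic shifts and the directed cyclopropanation remove that dependence.

## Alternatives that were turned down

**Alternative 1: Diels–Alder closure of ring B (C5–C6 and C9–C10).**
- Forward step: fluoride-induced 1,4-elimination releases furan-2,3-quinodimethane A2, which adds to the C5=C10 double bond of menthyloxy butenolide A1, anti to the menthyloxy group, to give cis-fused lactone A3.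
- For: it is convergent. Two C–C bonds, ring B, quaternary C10 and all carbons of ring C (as a furan) arrive in one step, and the auxiliary sets the absolute configuration.
- Against: C10 of A1 is a β,β-disubstituted, weakly activated dienophile carbon. The orientation of the unsymmetrical diene A2 (C6 or C9 to C5) rests on small electronic differences.
- Against: A3 still lacks ring A and the cyclopropane. The lactone carbonyl has to become C4, the acetal carbon has to be reduced to the C14 methyl, the silyloxyethyl arm has to become C1/C2, and the cyclopropane must still be placed cis to C14 without a directing group. The furan then needs regioselective oxidation to the enol lactone.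
- Comparison: Alternative 1 is stronger in convergence; the chosen route is linear. In its place the chosen route gives ring C at the correct oxidation level directly from 24 and fixes the cyclopropane by a directed step before ring B exists.

**Alternative 2: platinum cycloisomerisation forming ring A and the cyclopropane (C3–C1 and C3–C2).**
- Forward step: PtCl2 triggers a 1,2-acetoxy shift in enynyl acetate A4; the carbene at C3 cyclopropanates the vinyl group C1=C2 to give bicyclic enol acetate A5.
- For: one atom-economic catalytic step makes both small rings and leaves C4 as an enol acetate, a regiospecific C5 enolate precursor. For this region it is shorter than steps 12–14 of the chosen route.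
- Against: A4 has an acyclic quaternary C10 with four different carbon substituents that must be made as one enantiomer. The propargylic stereocentre is lost, so the cyclopropane face depends on discrimination between CH3 and CH(OMe)2.
- Against: the acetal carbon is only C9, so C8 needs a homologation. Alkylation of C5 would have to occur on the concave face. Rings B and C remain to be built, so a closure such as 22 to 24 would still be needed.
- Comparison: the chosen route is longer in ring A but sets C10, C5 and the cyclopropane by stereospecific steps.

**Alternative 3: cyclopropane C–H alkenylation closing ring A (C3–C4).**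
- Forward step: zerovalent palladium inserts into the C4–Br bond of bromide A6, cleaves a cyclopropyl C–H bond cis to C10 by concerted metalation–deprotonation and forms C3–C4, giving A7.
- For: ring A, the exocyclic methylene and the cis cyclopropane fusion form in one late step without a separate methylenation. The trans relation on the cyclohexane is easy to set, and the C8 ketal is a handle for a butenolide annulation. For ring A this is stronger in step economy.
- Against: the two CH2 groups of the cyclopropyl ring are diastereotopic and only one gives C2 cis to C14. The choice depends on a rotamer preference about C10–C1 in a six-membered palladacycle.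
- Against: A6 needs a quaternary C10 bearing cyclopropyl next to a 1-bromovinyl group on C5. Cyclopropylpalladium species can ring-open. Ring C still requires a C–C bond at C7 and oxidation-level changes.
- Comparison: the chosen route relies on sigmatropic shifts and a directed cyclopropanation for the four monomer stereocentres, and it makes C7–C8 and the C11 oxygen in one operation.

Key step: step 16

Assumption: oxime 22 and lactol 15 are used as isomer mixtures, because the centres concerned are lost later.

## Route

Step 1
Reactants: 1 3-methylcyclopent-2-en-1-one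
Product: 2 (R)-3-methylcyclopent-2-en-1-ol
Conditions: (S)-Me-CBS oxazaborolidine (10 mol %), BH3·SMe2, THF, −20 °C; MeOH
Reagents that add atoms: none
Why: Corey–Bakshi–Shibata reduction; the catalyst binds the ketone with the alkenyl branch in the large-group site and delivers hydride to one face, and 1,2-reduction is much faster than hydroboration of the trisubstituted alkene.

Step 2
Reactants: 2 (R)-3-methylcyclopent-2-en-1-ol; 3 triethyl orthoacetate
Product: 5 ethyl 2-[(1R)-1-methylcyclopent-2-en-1-yl]acetate, via mixed ketene acetal 4 (not isolated)
Conditions: EtCO2H (cat.), neat 3, 140 °C, EtOH distilled off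
Reagents that add atoms: none
Why: Johnson–Claisen rearrangement; the [3,3] shift of 4 is suprafacial on the cyclopentene, so the C9–C8 unit enters C10 on the face the oxygen leaves and the quaternary centre is set by chirality transfer.

Step 3
Reactants: 5 ethyl 2-[(1R)-1-methylcyclopent-2-en-1-yl]acetate
Product: 6 2-[(1R)-1-methylcyclopent-2-en-1-yl]acetaldehyde
Conditions: i-Bu2AlH (1.05 equiv), CH2Cl2, −78 °C; aq KNaC4H4O6
Reagents that add atoms: none
Why: Partial ester reduction; the aluminium hemiacetal is stable at −78 °C and gives the aldehyde only on work-up.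

Step 4
Reactants: 6 2-[(1R)-1-methylcyclopent-2-en-1-yl]acetaldehyde
Product: 7 (R)-3-(2,2-diethoxyethyl)-3-methylcyclopent-1-ene
Conditions: HC(OEt)3, EtOH, PPTS (cat.), 23 °C
Reagents that add atoms: triethyl orthoformate CCOC(OCC)OCC; ethanol CCO
Why: Acid-catalysed acetalisation driven by the orthoformate as water scavenger; the acetal holds C8 at the aldehyde level through the hydride, base, zinc and ylide steps that follow.

Step 5
Reactants: 7 (R)-3-(2,2-diethoxyethyl)-3-methylcyclopent-1-ene
Product: 8 (S)-4-(2,2-diethoxyethyl)-4-methylcyclopent-2-en-1-one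
Conditions: CrO3, 3,5-dimethylpyrazole, CH2Cl2, −20 °C
Reagents that add atoms: chromium trioxide O=[Cr](=O)=O
Why: Allylic oxidation with the chromium trioxide–dimethylpyrazole complex; the ring CH2 next to the alkene is the only allylic position with hydrogen (the other is quaternary C10), so it becomes the enone carbonyl with the double bond in place.

Step 6
Reactants: 8 (S)-4-(2,2-diethoxyethyl)-4-methylcyclopent-2-en-1-one
Product: 9 (1S,4R)-4-(2,2-diethoxyethyl)-4-methylcyclopent-2-en-1-ol
Conditions: (R)-Me-CBS oxazaborolidine (10 mol %), BH3·SMe2, THF, −30 °C; MeOH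
Reagents that add atoms: none
Why: Corey–Bakshi–Shibata reduction under catalyst control; the two substituents on the remote quaternary centre differ little, so the catalyst decides the face and should give the hydroxyl cis to the methyl group, the face on which C6 must enter.

Step 7
Reactants: 9 (1S,4R)-4-(2,2-diethoxyethyl)-4-methylcyclopent-2-en-1-ol; 3 triethyl orthoacetate
Product: 11 ethyl 2-[(1S,5R)-5-(2,2-diethoxyethyl)-5-methylcyclopent-2-en-1-yl]acetate, via mixed ketene acetal 10 (not isolated)
Conditions: 3 (excess), EtCO2H (cat.), xylene, 140 °C
Reagents that add atoms: none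
Why: Johnson–Claisen rearrangement; the suprafacial shift delivers C6–C7 to C5 on the face of the leaving oxygen, so C5 is set cis to C14 and trans to the acetal arm, and the double bond moves to C3=C4.

Step 8
Reactants: 11 ethyl 2-[(1S,5R)-5-(2,2-diethoxyethyl)-5-methylcyclopent-2-en-1-yl]acetate
Product: 13 cis-fused iodolactone (4-(2,2-diethoxyethyl)-6-iodo-4-methylhexahydro-2H-cyclopenta[b]furan-2-one; iodine trans to the ring oxygen), via carboxylic acid 12 (not isolated)
Conditions: LiOH, THF/H2O, 23 °C; then NaHCO3, I2, KI, 0 °C, dark
Reagents that add atoms: iodine II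
Why: Saponification then iodolactonisation; the carboxylate opens the iodonium ion anti, and a five-membered lactone on a cyclopentane can only be cis-fused, so oxygen enters C4 on the face of C6 and iodine goes to C3 on the opposite face.

Step 9
Reactants: 13 cis-fused iodolactone
Product: 14 4-(2,2-diethoxyethyl)-4-methyl-3,3a,4,6a-tetrahydro-2H-cyclopenta[b]furan-2-one (cis-fused allylic lactone)
Conditions: DBU, toluene, 90 °C
Reagents that add atoms: none
Why: E2 dehydroiodination; only a C1 hydrogen is anti-periplanar to the C3–I bond (H-4 is syn to iodine), so the alkene forms at C1=C3.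

Step 10
Reactants: 14 cis-fused allylic lactone
Product: 15 corresponding lactol (2-hydroxy compound; anomer mixture)
Conditions: i-Bu2AlH (1.1 equiv), CH2Cl2, −78 °C; aq KNaC4H4O6
Reagents that add atoms: none
Why: Half-reduction of a γ-lactone at low temperature; the acetal and the alkene are inert to the hydride.

Step 11
Reactants: 15 lactol; 16 methyl 2-(triphenyl-λ5-phosphanylidene)propanoate
Product: 17 methyl (E)-4-[2-(2,2-diethoxyethyl)-5-hydroxy-2-methylcyclopent-3-en-1-yl]-2-methylbut-2-enoate (hydroxyl, methyl and butenoate arm on one face)
Conditions: toluene, 80 °C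
Reagents that add atoms: none
Why: Wittig olefination of the open hydroxy aldehyde form with a stabilised ylide should give the (E)-trisubstituted enoate and frees the C4 hydroxyl cis to the side chain; the α-methyl group slows an oxa-Michael return.

Step 12
Reactants: 17 hydroxy enoate
Product: 18 methyl (E)-4-[4-(2,2-diethoxyethyl)-2-hydroxy-4-methylbicyclo[3.1.0]hexan-3-yl]-2-methylbut-2-enoate (hydroxyl, butenoate arm, methyl and cyclopropane CH2 on one face)
Conditions: Et2Zn, CH2I2, CH2Cl2, 0 → 23 °C
Reagents that add atoms: diiodomethane ICI
Why: Hydroxyl-directed Simmons–Smith cyclopropanation (Furukawa conditions); the zinc alkoxide delivers CH2 to the face of the C4 hydroxyl, which sets C1 and C3 with C2 β (cis to C6 and C14), and the electron-poor enoate does not react with the electrophilic carbenoid.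

Step 13
Reactants: 18 cyclopropyl carbinol
Product: 19 methyl (E)-4-[4-(2,2-diethoxyethyl)-4-methyl-2-oxobicyclo[3.1.0]hexan-3-yl]-2-methylbut-2-enoate
Conditions: Dess–Martin periodinane, NaHCO3, CH2Cl2, 23 °C
Reagents that add atoms: none
Why: Dess–Martin oxidation turns the directing hydroxyl into the C4 ketone under buffered, non-basic conditions, so the α-stereocentre C5 should not epimerise.

Step 14
Reactants: 19 cyclopropyl ketone
Product: 20 methyl (E)-4-[4-(2,2-diethoxyethyl)-4-methyl-2-methylidenebicyclo[3.1.0]hexan-3-yl]-2-methylbut-2-enoate
Conditions: Zn, CH2Br2, TiCl4, THF/CH2Cl2, 0 → 23 °C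
Reagents that add atoms: dibromomethane BrCBr
Why: Lombardo–Takai methylenation; the gem-dimetallic reagent is non-basic, suits hindered enolisable ketones and leaves esters alone, and it installs C15.

Step 15
Reactants: 20 acetal
Product: 22 methyl (E)-4-[4-(2-(hydroxyimino)ethyl)-4-methyl-2-methylidenebicyclo[3.1.0]hexan-3-yl]-2-methylbut-2-enoate (ring A aldoxime), via free aldehyde 21 (not isolated)
Conditions: NH2OH·HCl, THF/H2O, 23 °C; then NaOAc
Reagents that add atoms: hydroxylamine hydrochloride NO.Cl
Why: The mild acidity of hydroxylammonium chloride hydrolyses the acyclic acetal, and the aldehyde is trapped at once by oxime condensation; the enoate and the vinylcyclopropane should tolerate this pH.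

Step 16
Reactants: 22 ring A aldoxime
Product: 24 ring B-fused isoxazoline methyl ester (C8=N–O–C11; H-7 α), via nitrile oxide 23 (not isolated)
Conditions: aq NaOCl, Et3N (cat.), CH2Cl2, 0 → 23 °C, slow addition at high dilution
Reagents that add atoms: none
Why: Hypochlorite oxidises the aldoxime to nitrile oxide 23, which adds to the C7=C11 enoate in a concerted, suprafacial (3+2) cycloaddition, forming C7–C8 and O–C11 together. The closest known reaction type is the intramolecular nitrile oxide–alkene cycloaddition with a four-atom tether. Ring B closes in the fused mode as a six-membered carbocycle, because the dipole carbon C8 bonds to the proximal alkene carbon C7 across the tether C9–C10–C5–C6. The five-membered isoxazoline forms in the same event, fused to ring B at C7–C8. C7 is controlled by a chair-like tether in which the trans-disposed C5 and C10 substituents hold the forming ring and C11 sits equatorially; C11 follows from C7 through the (E)-alkene geometry. The step needs regiochemistry and chemoselectivity only, since C7 and C11 become sp2 later and either diastereomer converges. The tether length excludes the bridged regioisomer, and oxygen goes to the ester-bearing carbon as in additions to methacrylates. Addition to C4=C15 would require a strained bridged bicyclo[2.2.1] closure and should not compete.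

Step 17
Reactants: 24 isoxazoline
Product: 26 β-hydroxy ketone (C8 ketone; C11 tertiary alcohol bearing methyl and CO2Me), via hydroxy imine 25 (not isolated)
Conditions: Mo(CO)6, MeCN/H2O (15:1), 80 °C
Reagents that add atoms: water O
Why: Reductive N–O cleavage by zerovalent molybdenum followed by hydrolysis of the imine unmasks the aldol pattern; unlike hydrogenolysis it leaves the alkenes and the cyclopropane untouched, and water intercepts the imine before it can acylate.

Step 18
Reactants: 26 β-hydroxy ketone
Product: 28 chloranthalactone A, via alkylidene keto ester 27 (not isolated)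
Conditions: p-TsOH·H2O (cat.), toluene, 90 °C, 4 Å molecular sieves
Reagents that add atoms: none
Why: Acid-catalysed aldol dehydration gives C7=C11; the C8 ketone enolises toward C9 and the enol oxygen attacks the ester with loss of methanol, the pattern of a pyruvate-aldol butenolide annulation; the alkene isomers equilibrate through the dienol and only the Z form can lactonise.

Step 19
Reactants: 28 chloranthalactone A (two molecules)
Product: 29 CNP0265879.1 (anti head-to-head [2+2] dimer)
Conditions: hν (about 350 nm), degassed MeCN (0.2 M), 23 °C
Reagents that add atoms: none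
Why: [2+2] photodimerisation of the enol-lactone alkene C8=C9; bonding C9 to C9′ first leaves two allylic, oxygen-stabilised radicals at C8 and C8′ that close, which gives the head-to-head dimer; both partners should react on the α face, away from the C14 methyl and the cyclopropane, in the anti arrangement, which sets C8, C9, C8′ and C9′.

## Compound list

1 | 3-methylcyclopent-2-en-1-one | CC1=CC(=O)CC1 | starting material
2 | (R)-3-methylcyclopent-2-en-1-ol | CC1=C[C@H](O)CC1 | intermediate
3 | triethyl orthoacetate | CC(OCC)(OCC)OCC | starting material
4 | (R)-3-(1-ethoxyvinyloxy)-1-methylcyclopent-1-ene (mixed ketene acetal) | C=C(OCC)O[C@H]1C=C(C)CC1 | intermediate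
5 | ethyl 2-[(1R)-1-methylcyclopent-2-en-1-yl]acetate | CCOC(=O)C[C@]1(C)C=CCC1 | intermediate
6 | 2-[(1R)-1-methylcyclopent-2-en-1-yl]acetaldehyde | O=CC[C@]1(C)C=CCC1 | intermediate
7 | (R)-3-(2,2-diethoxyethyl)-3-methylcyclopent-1-ene | CCOC(OCC)C[C@]1(C)C=CCC1 | intermediate
8 | (S)-4-(2,2-diethoxyethyl)-4-methylcyclopent-2-en-1-one | CCOC(OCC)C[C@]1(C)C=CC(=O)C1 | intermediate
9 | (1S,4R)-4-(2,2-diethoxyethyl)-4-methylcyclopent-2-en-1-ol (OH cis to CH3) | CCOC(OCC)C[C@]1(C)C=C[C@@H](O)C1 | intermediate
10 | 1-ethoxyvinyl ether of 9 (mixed ketene acetal) | CCOC(OCC)C[C@]1(C)C=C[C@@H](OC(=C)OCC)C1 | intermediate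
11 | ethyl 2-[(1S,5R)-5-(2,2-diethoxyethyl)-5-methylcyclopent-2-en-1-yl]acetate | CCOC(OCC)C[C@]1(C)[C@@H](CC(=O)OCC)C=CC1 | intermediate
12 | 2-[(1S,5R)-5-(2,2-diethoxyethyl)-5-methylcyclopent-2-en-1-yl]acetic acid | CCOC(OCC)C[C@]1(C)[C@@H](CC(=O)O)C=CC1 | intermediate
13 | cis-fused iodolactone, 4-(2,2-diethoxyethyl)-6-iodo-4-methylhexahydro-2H-cyclopenta[b]furan-2-one (I trans to ring O; CH3 cis to the lactone CH2) | CCOC(OCC)C[C@@]1(C)C[C@@H](I)[C@@H]2OC(=O)C[C@H]12 | intermediate
14 | cis-fused allylic lactone, 4-(2,2-diethoxyethyl)-4-methyl-3,3a,4,6a-tetrahydro-2H-cyclopenta[b]furan-2-one | CCOC(OCC)C[C@@]1(C)C=C[C@@H]2OC(=O)C[C@H]12 | intermediate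
15 | lactol of 14 (anomer mixture) | CCOC(OCC)C[C@@]1(C)C=C[C@@H]2OC(O)C[C@H]12 | intermediate
16 | methyl 2-(triphenyl-λ5-phosphanylidene)propanoate | COC(=O)C(C)=P(c1ccccc1)(c1ccccc1)c1ccccc1 | starting material
17 | methyl (E)-4-[2-(2,2-diethoxyethyl)-5-hydroxy-2-methylcyclopent-3-en-1-yl]-2-methylbut-2-enoate (OH, CH3 and butenoate arm cis) | CCOC(OCC)C[C@@]1(C)C=C[C@H](O)[C@@H]1C/C=C(\C)C(=O)OC | intermediate
18 | methyl (E)-4-[4-(2,2-diethoxyethyl)-2-hydroxy-4-methylbicyclo[3.1.0]hexan-3-yl]-2-methylbut-2-enoate (OH, butenoate arm, CH3 and cyclopropane CH2 cis) | CCOC(OCC)C[C@@]1(C)[C@@H]2C[C@@H]2[C@H](O)[C@@H]1C/C=C(\C)C(=O)OC | intermediate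
19 | methyl (E)-4-[4-(2,2-diethoxyethyl)-4-methyl-2-oxobicyclo[3.1.0]hexan-3-yl]-2-methylbut-2-enoate | CCOC(OCC)C[C@@]1(C)[C@@H]2C[C@@H]2C(=O)[C@@H]1C/C=C(\C)C(=O)OC | intermediate
20 | methyl (E)-4-[4-(2,2-diethoxyethyl)-4-methyl-2-methylidenebicyclo[3.1.0]hexan-3-yl]-2-methylbut-2-enoate | CCOC(OCC)C[C@@]1(C)[C@@H]2C[C@@H]2C(=C)[C@@H]1C/C=C(\C)C(=O)OC | intermediate
21 | methyl (E)-2-methyl-4-[4-methyl-2-methylidene-4-(2-oxoethyl)bicyclo[3.1.0]hexan-3-yl]but-2-enoate | O=CC[C@@]1(C)[C@@H]2C[C@@H]2C(=C)[C@@H]1C/C=C(\C)C(=O)OC | intermediate
22 | ring A aldoxime, methyl (E)-4-[4-(2-(hydroxyimino)ethyl)-4-methyl-2-methylidenebicyclo[3.1.0]hexan-3-yl]-2-methylbut-2-enoate | C=C1[C@H]2C[C@H]2[C@](C)(CC=NO)[C@H]1C/C=C(\C)C(=O)OC | intermediate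
23 | nitrile oxide of 22 | C=C1[C@H]2C[C@H]2[C@](C)(CC#[N+][O-])[C@H]1C/C=C(\C)C(=O)OC | intermediate
24 | ring B-fused isoxazoline methyl ester (C8=N–O–C11; H-5 α, H-7 α, C14 β) | C=C1[C@H]2C[C@H]2[C@@]2(C)[C@H]1C[C@H]1C(=NO[C@]1(C)C(=O)OC)C2 | intermediate
25 | β-hydroxy imine from 24 | C=C1[C@H]2C[C@H]2[C@@]2(C)[C@H]1C[C@@H](C(=N)C2)[C@](C)(O)C(=O)OC | intermediate
26 | β-hydroxy ketone (C8 ketone; C7 bears C11(OH)(CH3)CO2Me) | C=C1[C@H]2C[C@H]2[C@@]2(C)[C@H]1C[C@@H](C(=O)C2)[C@](C)(O)C(=O)OC | intermediate
27 | (Z)-alkylidene keto ester (C7=C11, C8 ketone) | C=C1[C@H]2C[C@H]2[C@@]2(C)[C@H]1C/C(C(=O)C2)=C(\C)C(=O)OC | intermediate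
28 | chloranthalactone A | C=C1[C@H]2C[C@H]2[C@@]2(C)[C@H]1CC1=C(C)C(=O)OC1=C2 | intermediate
29 | CNP0265879.1, anti head-to-head [2+2] dimer of 28 | C=C1[C@H]2C[C@H]2[C@@]2(C)[C@H]1CC1=C(C)C(=O)O[C@]13[C@H]2[C@H]1[C@@]2(C)[C@@H]4C[C@@H]4C(=C)[C@@H]2CC2=C(C)C(=O)O[C@@]213 | target

## Step count and least certain steps

Total step count: 19. Longest linear sequence: 19 steps, from 1.

**Step 16 (key step).** The nitrile oxide may dimerise to a furoxan if addition to the trisubstituted, α-branched enoate is slow, and hypochlorite may chlorinate the electron-rich C4=C15 alkene. The fallback avoids both oxidant and free nitrile oxide by a silyl nitronate cycloaddition. It sets out from acetal 20: mild acid hydrolysis gives aldehyde 21, which NaBH4 reduces to the primary alcohol F1. Iodine, triphenylphosphine and imidazole convert it into the iodide F2, and NaNO2 in DMF gives the nitroalkane F3. Me3SiCl and Et3N form the silyl nitronate F4, which cyclises onto the enoate to the N-silyloxyisoxazolidine F5. Acid-induced loss of silanol gives isoxazoline 24, where the route is rejoined.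

**Step 5.** Oxygen may be delivered at the neopentyl end of the allyl system to give the transposed enone, and the acetal C–H may be attacked. The fallback sets out from 7: allylic hydroxylation with catalytic SeO2 and t-BuOOH proceeds by an ene reaction and a [2,3] shift that can only place oxygen on the ring CH2 carbon, giving the allylic alcohol F6 as an epimer mixture. MnO2 oxidises it to enone 8.

**Step 7.** The allylic alcohol may eliminate to a cyclopentadiene or the acetal may exchange under acid at 140 °C, and bond formation next to the quaternary centre may be slow. The fallback sets out from 9: acetylation gives the acetate F7. LiN(i-Pr)2 and Me3SiCl at −78 °C give the silyl ketene acetal F8, which undergoes an Ireland–Claisen shift on warming to the silyl ester F9. Aqueous work-up gives acid 12, which enters the iodolactonisation of step 8 without the saponification.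

**Step 18.** Acid may move the C4=C15 double bond into the ring or open the cyclopropane, and 26 may undergo retro-aldol cleavage. The fallback sets out from 26: neutral dehydration with Martin sulfurane gives 27, now isolated. LiOH hydrolysis gives the keto acid F10, and Ac2O with NaOAc closes the enol lactone to 28.

**Step 19.** Head-to-tail or syn dimers may form and face selectivity may be lost on direct excitation. A small amount of the minor enantiomer of 28 would also give heterochiral dimers, so the enantiomeric purity of an earlier intermediate, such as lactone 14, should be raised if needed. The fallback goes from 28 to 29 by triplet sensitisation (thioxanthone, 405 nm), which changes the reacting excited state; failing that, the crystalline solid is irradiated. No new compound is involved.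

## Further compounds

F1 | step 16 | methyl (E)-4-[4-(2-hydroxyethyl)-4-methyl-2-methylidenebicyclo[3.1.0]hexan-3-yl]-2-methylbut-2-enoate | OCC[C@@]1(C)[C@@H]2C[C@@H]2C(=C)[C@@H]1C/C=C(\C)C(=O)OC
F2 | step 16 | methyl (E)-4-[4-(2-iodoethyl)-4-methyl-2-methylidenebicyclo[3.1.0]hexan-3-yl]-2-methylbut-2-enoate | ICC[C@@]1(C)[C@@H]2C[C@@H]2C(=C)[C@@H]1C/C=C(\C)C(=O)OC
F3 | step 16 | methyl (E)-2-methyl-4-[4-methyl-2-methylidene-4-(2-nitroethyl)bicyclo[3.1.0]hexan-3-yl]but-2-enoate | [O-][N+](=O)CC[C@@]1(C)[C@@H]2C[C@@H]2C(=C)[C@@H]1C/C=C(\C)C(=O)OC
F4 | step 16 | trimethylsilyl nitronate of F3 | C[Si](C)(C)O[N+]([O-])=CC[C@@]1(C)[C@@H]2C[C@@H]2C(=C)[C@@H]1C/C=C(\C)C(=O)OC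
F5 | step 16 | N-(trimethylsilyloxy)isoxazolidine corresponding to 24 | C=C1[C@H]2C[C@H]2[C@@]2(C)[C@H]1C[C@H]1C(N(O[Si](C)(C)C)O[C@]1(C)C(=O)OC)C2
F6 | step 5 | (4R)-4-(2,2-diethoxyethyl)-4-methylcyclopent-2-en-1-ol (C1 epimer mixture) | CCOC(OCC)C[C@]1(C)C=CC(O)C1
F7 | step 7 | (1S,4R)-4-(2,2-diethoxyethyl)-4-methylcyclopent-2-en-1-yl acetate | CCOC(OCC)C[C@]1(C)C=C[C@@H](OC(C)=O)C1
F8 | step 7 | 1-(trimethylsilyloxy)vinyl ether of 9 (silyl ketene acetal) | CCOC(OCC)C[C@]1(C)C=C[C@@H](OC(=C)O[Si](C)(C)C)C1
F9 | step 7 | trimethylsilyl 2-[(1S,5R)-5-(2,2-diethoxyethyl)-5-methylcyclopent-2-en-1-yl]acetate | CCOC(OCC)C[C@]1(C)[C@@H](CC(=O)O[Si](C)(C)C)C=CC1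
F10 | step 18 | carboxylic acid of 27 ((Z)-alkylidene keto acid) | C=C1[C@H]2C[C@H]2[C@@]2(C)[C@H]1C/C(C(=O)C2)=C(\C)C(=O)O
F0 | step 19 | none | none
A1 | alternative 1 | 4-[2-(tert-butyldimethylsilyloxy)ethyl]-5-menthyloxyfuran-2(5H)-one | O=C1C=C(CCO[Si](C)(C)C(C)(C)C)[C@@H](O[C@@H]2C[C@H](C)CC[C@H]2C(C)C)O1
A2 | alternative 1 | 4-methyl-2,3-dimethylidene-2,3-dihydrofuran (furan-2,3-quinodimethane) | C=C1OC=C(C)C1=C
A3 | alternative 1 | furan-fused cis-lactone cycloadduct | Cc1coc2c1C[C@H]3C(=O)O[C@H](O[C@@H]4C[C@H](C)CC[C@H]4C(C)C)[C@@]3(CCO[Si](C)(C)C(C)(C)C)C2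
A4 | alternative 2 | 4-(dimethoxymethyl)-4-methylhex-5-en-1-yn-3-yl acetate | C#CC(OC(C)=O)[C@](C)(C=C)C(OC)OC
A5 | alternative 2 | 4-(dimethoxymethyl)-4-methylbicyclo[3.1.0]hex-2-en-2-yl acetate | CC(=O)OC1=C[C@@](C)(C(OC)OC)[C@@H]2C[C@H]12
A6 | alternative 3 | 8-(1-bromoethenyl)-7-cyclopropyl-7-methyl-1,4-dioxaspiro[4.5]decane (bromoethenyl trans to cyclopropyl) | C=C(Br)[C@@H]1CCC2(OCCO2)C[C@@]1(C)C1CC1
A7 | alternative 3 | lindenane C8 dioxolane with C4=C15 | C=C1[C@H]2C[C@H]2[C@@]2(C)[C@H]1CCC1(OCCO1)C2
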